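**Plan**
1. Numbering used below (Stemona): pyrrole C1–C2–C3–N4; azepane C5–C8; C9; C9a; carbocycle C10 (Et), C11 (O), C12; fused lactone C13 (Me), C14; side lactone C18 (O), C19, C20 (Me), C21 (C=O).
2. Retrosynthesis: cut O–C18 and C20–C21 together (side lactone from a C3-butadienyl group and CO2), then C18=C19 and C3–C18, then C12=C13/O–C14 and C11–O, then the pyrrole (C1–C2, C3–N4) and N4–C9a, then C1–C9a, C8–C9 and C9–C10.
3. Forward: Michael adduct, cyclohexane-1,3-dione, azepane (enaminone), pyrrole, fused butenolide, saturated lactone, formyl, diene, side lactone last.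
4. Stereochemistry: C10 from the catalytic Michael addition; C9 and C11 by equilibration trans to their ring neighbours; C12 and C13 by syn-hydrogenation from the convex face; C20 from the chiral ligand on copper and C18 from the chiral phosphoric acid in the key step.
5. Enabling feature: the electron-rich pyrrole ring (N4 lone pair relayed through C3 to exocyclic C18) stabilises the C18-bound allylcopper, which sends CO2 to C20, and then the C18 cation (azafulvenium) onto which the carboxylate oxygen closes.

Key step: step 12

Remark: where a catalyst antipode is written (step 1 and the fallback reduction), it is the one expected by analogy; the sense of induction is to be confirmed on a model and the other antipode used if it is opposite. For each catalyst of step 12, a run on a model settles the choice of enantiomer.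

Step 1
Reactants: 1 dibenzyl malonate; 2 (E)-hex-3-en-2-one
Product: 3 dibenzyl 2-[(3S)-5-oxohexan-3-yl]propanedioate
Conditions: 9-amino-9-deoxy-epi-quinidine (10 mol %), PhCO2H (20 mol %), THF, rt
Reagents that add atoms: none
Why: Iminium-catalysed asymmetric Michael addition of a malonate to an acyclic enone; the catalyst shields one face of the β-carbon, so it sets C10 (S in 3, which becomes 10R in the target).

Step 2
Reactants: 3; 4 benzyl N-(4-bromobutyl)carbamate
Product: 5 dibenzyl 2-[4-(benzyloxycarbonylamino)butyl]-2-[(3S)-5-oxohexan-3-yl]propanedioate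
Conditions: NaH (1.05 equiv), DMF, 0 °C; then 4, NaI (cat.), 50 °C
Reagents that add atoms: none
Why: Malonate alkylation (SN2) at the most acidic C–H of 3 forms C8–C9; no stereocentre is formed and C10 is untouched.

Step 3
Reactants: 5
Product: 6 benzyl (6S)-1-[4-(benzyloxycarbonylamino)butyl]-6-ethyl-2,4-dioxocyclohexane-1-carboxylate (epimers at C1 of the ring)
Conditions: LiN(SiMe3)2 (3.2 equiv), THF, −78 to 0 °C; aq. HCl quench
Reagents that add atoms: none
Why: Intramolecular Claisen (Dieckmann-type) condensation: the kinetic methyl-ketone enolate attacks one benzyl ester (6-exo-trig) and deprotonation of the resulting 1,3-dione drives it; the quaternary carbon formed is a mixture that is erased in step 4.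

Step 4
Reactants: 6
Product: 8 (5aR,6S)-6-ethyl-1,2,3,4,5,5a,6,7-octahydro-8H-1-benzazepin-8-one, via aminobutyl dione 7 (not isolated)
Conditions: H2 (1 atm), 10% Pd/C, EtOH, rt; filter; AcOH (cat.), toluene, 80 °C
Reagents that add atoms: none
Why: Hydrogenolysis of the benzyl ester and benzyl carbamate, decarboxylation of the β-keto acid and intramolecular amine–dione condensation (enaminone formation) close the azepane; C9 is protonated under equilibrating conditions and should settle trans to the C10 ethyl group, both pseudo-equatorial.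

Step 5
Reactants: 8; 9 2-chloroacetaldehyde
Product: 10 (9R,10S)-10-ethyl-12-oxo tricyclic pyrrole (azepane N4/C5–C8/C9 and cyclohexanone C9–C12 fused to the pyrrole; C2–H and C3–H free)
Conditions: 9 (50 wt % aq.), NaHCO3, EtOH–H2O, 60 °C
Reagents that add atoms: none
Why: Hantzsch-type pyrrole annulation of a cyclic secondary enaminone with an α-halo aldehyde (alkylation, then cyclodehydration), the standard route to 4-oxo-4,5,6,7-tetrahydroindoles; no stereocentre is formed.

Step 6
Reactants: 10
Product: 11 (9R,10R,11S)-10-ethyl-11-hydroxy-12-oxo tricyclic pyrrole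
Conditions: KN(SiMe3)2, THF, −78 °C; 2-(phenylsulfonyl)-3-phenyloxaziridine; aq. NH4Cl; DBU (cat.), CH2Cl2 if C11 epimers need equilibrating
Reagents that add atoms: 2-(phenylsulfonyl)-3-phenyloxaziridine, O=S(=O)(c1ccccc1)N1OC1c1ccccc1
Why: Enolate α-hydroxylation with an N-sulfonyloxaziridine at C11, anti to the vicinal C10 ethyl group; because C11 is α to the ketone, the ketol can also be equilibrated to the trans-diequatorial 11S isomer.

Step 7
Reactants: 11; 12 2-(diethoxyphosphoryl)propanoic acid
Product: 13 (9R,10R,11S)-11-[2-(diethoxyphosphoryl)propanoyloxy]-10-ethyl-12-oxo tricyclic pyrrole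
Conditions: DCC, DMAP (cat.), CH2Cl2, 0 °C to rt
Reagents that add atoms: none
Why: Carbodiimide (Steglich) esterification of the secondary alcohol; ring stereocentres are untouched and the phosphonate α-carbon becomes sp2 in step 8.

Step 8
Reactants: 13
Product: 14 (9R,10R,11S)-fused butenolide (C12=C13, C13 methyl, C14 carbonyl, O on C11)
Conditions: LiCl, DBU, MeCN, rt to 50 °C
Reagents that add atoms: none
Why: Intramolecular Horner–Wadsworth–Emmons olefination of the C12 ketone by the tethered phosphonate closes the five-membered butenolide; no new stereocentre.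

Step 9
Reactants: 14
Product: 15 (9R,10R,11S,12R,13R)-tetracyclic lactone (cis-fused α-methyl-γ-butyrolactone; C3–H free)
Conditions: H2 (5 atm), 10% Pd/C, EtOAc, rt
Reagents that add atoms: none
Why: Heterogeneous syn-hydrogenation delivers hydrogen to C12 and C13 from the butenolide face that carries H11 (the other face is blocked by C10 and its ethyl group), giving the cis-fused lactone with H11, H12 and H13 all cis and the C13 methyl on the concave face.

Step 10
Reactants: 15
Product: 17 (9R,10R,11S,12R,13R)-3-formyl tetracyclic lactone, via iminium chloride 16 (not isolated)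
Conditions: POCl3, DMF, ClCH2CH2Cl, 0 °C to rt; then H2O, NaOAc, 40 °C
Reagents that add atoms: N,N-dimethylformamide, CN(C)C=O; water, O
Why: Vilsmeier–Haack formylation at the only free pyrrole α-position (C3), preferred over β-C2; no stereocentre is formed and the lactone is stable to the conditions.

Step 11
Reactants: 17; 18 allyltriphenylphosphonium bromide
Product: 19 (9R,10R,11S,12R,13R)-3-[(E)-buta-1,3-dien-1-yl] tetracyclic lactone (an E/Z mixture at C18=C19 is acceptable)
Conditions: 18, KN(SiMe3)2 (0.95 equiv to 18), THF, −78 °C; then 17, −78 to 0 °C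
Reagents that add atoms: none
Why: Wittig olefination with the semi-stabilised allylic ylide gives the 1,3-diene; the C18=C19 geometry is erased in step 12, and the ylide is too weakly basic to enolise the lactone.

Step 12
Reactants: 19; 20 carbon dioxide
Product: 23 target CNP0232452.4, via silyl ester 21 (not isolated), via butenoic acid 22 (not isolated)
Conditions: Cu(OAc)2 (5 mol %), DTBM-SEGPHOS (6 mol %, the enantiomer that delivers 20S), (EtO)3SiH (1.3 equiv), CO2 (1 atm), THF, rt; then H2O (3 equiv), TRIP (20 mol %, the enantiomer that delivers 18R), toluene, −30 °C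
Reagents that add atoms: none
Why: Proposed new method: the ligated monovalent copper hydride adds across the terminal C20=C22 bond (H to C22, which becomes the C20 methyl group), the allylcopper equilibrates to the pyrrole-stabilised C18-bound form, and this attacks CO2 through a six-membered SE2' transition state at C20, forming C20–C21 with the ligand controlling the C20 face (20S) and releasing silyl ester 21 by exchange with the silane. The closest known reaction types are the copper-hydride-catalysed enantioselective reductive carboxylation of 1-aryl-1,3-dienes with CO2 and the Brønsted-acid hydrolactonisation of 4-aryl-but-3-enoic acids; new is their union in one flask on a 2-dienylpyrrole, stopped at the carboxylate level. After hydrolysis to acid 22, the chiral phosphoric acid protonates C19 of the enamine-like 2-vinylpyrrole, and the azafulvenium ion (charge shared by C18, C3 and N4) is captured by the carboxyl oxygen in a 5-exo-trig closure that forms O–C18 and the γ-lactone ring. C18 (18R, trans to the C20 methyl) is set in this ion pair by the chiral phosphate, not by the remote core. The step needs regioselectivity for C20 over C18 (secured by the SE2' path from the C18–Cu species and by conjugation of the new C18=C19 bond with the pyrrole), chemoselectivity over reduction of the C14 lactone and the silyl ester (a slight excess of a mild silane at rt), and kinetic control at C18 (low temperature and short acid contact, because the 18-epimer with cis methyl is expected to be the more stable).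

**Compound list**
1 | dibenzyl malonate | O=C(CC(=O)OCc1ccccc1)OCc1ccccc1 | starting material
2 | (E)-hex-3-en-2-one | CC/C=C/C(C)=O | starting material
3 | dibenzyl 2-[(3S)-5-oxohexan-3-yl]propanedioate | CC[C@H](C(C(=O)OCc1ccccc1)C(=O)OCc1ccccc1)CC(C)=O | intermediate
4 | benzyl N-(4-bromobutyl)carbamate | O=C(NCCCCBr)OCc1ccccc1 | starting material
5 | dibenzyl 2-[4-(benzyloxycarbonylamino)butyl]-2-[(3S)-5-oxohexan-3-yl]propanedioate | CC[C@H](C(CCCCNC(=O)OCc1ccccc1)(C(=O)OCc1ccccc1)C(=O)OCc1ccccc1)CC(C)=O | intermediate
6 | benzyl (6S)-1-[4-(benzyloxycarbonylamino)butyl]-6-ethyl-2,4-dioxocyclohexane-1-carboxylate (C1 epimers) | CC[C@H]1CC(=O)CC(=O)C1(CCCCNC(=O)OCc2ccccc2)C(=O)OCc2ccccc2 | intermediate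
7 | (4R,5S)-4-(4-aminobutyl)-5-ethylcyclohexane-1,3-dione (not isolated) | CC[C@H]1CC(=O)CC(=O)[C@@H]1CCCCN | intermediate
8 | (5aR,6S)-6-ethyl-1,2,3,4,5,5a,6,7-octahydro-8H-1-benzazepin-8-one | CC[C@H]1CC(=O)C=C2[C@@H]1CCCCN2 | intermediate
9 | 2-chloroacetaldehyde | ClCC=O | starting material
10 | (9R,10S)-10-ethyl-12-oxo tricyclic pyrrole | CC[C@H]1CC(=O)c2ccn3c2[C@@H]1CCCC3 | intermediate
11 | (9R,10R,11S)-10-ethyl-11-hydroxy-12-oxo tricyclic pyrrole | CC[C@H]1[C@H](O)C(=O)c2ccn3c2[C@@H]1CCCC3 | intermediate
12 | 2-(diethoxyphosphoryl)propanoic acid | CC(C(=O)O)P(=O)(OCC)OCC | starting material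
13 | (9R,10R,11S)-11-[2-(diethoxyphosphoryl)propanoyloxy]-10-ethyl-12-oxo tricyclic pyrrole | CC[C@H]1[C@H](OC(=O)C(C)P(=O)(OCC)OCC)C(=O)c2ccn3c2[C@@H]1CCCC3 | intermediate
14 | (9R,10R,11S)-fused butenolide | CC[C@H]1[C@@H]2OC(=O)C(C)=C2c2ccn3c2[C@@H]1CCCC3 | intermediate
15 | (9R,10R,11S,12R,13R)-tetracyclic lactone, C3–H | CC[C@H]1[C@@H]2OC(=O)[C@H](C)[C@@H]2c2ccn3c2[C@@H]1CCCC3 | intermediate
16 | C3 dimethyliminium chloride of 15 (not isolated) | CC[C@H]1[C@@H]2OC(=O)[C@H](C)[C@@H]2c2cc(C=[N+](C)C)n3c2[C@@H]1CCCC3.[Cl-] | intermediate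
17 | 3-formyl tetracyclic lactone | CC[C@H]1[C@@H]2OC(=O)[C@H](C)[C@@H]2c2cc(C=O)n3c2[C@@H]1CCCC3 | intermediate
18 | allyltriphenylphosphonium bromide | C=CC[P+](c1ccccc1)(c1ccccc1)c1ccccc1.[Br-] | starting material
19 | 3-[(E)-buta-1,3-dien-1-yl] tetracyclic lactone | CC[C@H]1[C@@H]2OC(=O)[C@H](C)[C@@H]2c2cc(/C=C/C=C)n3c2[C@@H]1CCCC3 | intermediate
20 | carbon dioxide | O=C=O | starting material
21 | triethoxysilyl (2S)-2-methyl-4-(tetracycl-3-yl)but-3-enoate (not isolated; alkene geometry not fixed) | CC[C@H]1[C@@H]2OC(=O)[C@H](C)[C@@H]2c2cc(C=C[C@H](C)C(=O)O[Si](OCC)(OCC)OCC)n3c2[C@@H]1CCCC3 | intermediate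
22 | (2S)-2-methyl-4-(tetracycl-3-yl)but-3-enoic acid (not isolated) | CC[C@H]1[C@@H]2OC(=O)[C@H](C)[C@@H]2c2cc(C=C[C@H](C)C(=O)O)n3c2[C@@H]1CCCC3 | intermediate
23 | CNP0232452.4, (9R,10R,11S,12R,13R,18R,20S) | CC[C@H]1[C@@H]2OC(=O)[C@H](C)[C@@H]2c2cc([C@H]3C[C@H](C)C(=O)O3)n3c2[C@@H]1CCCC3 | target

**Count**
Total steps: 12. Longest linear sequence: 12 steps (from 1 and 2 to 23).

**Steps most likely to fail, with fallbacks**

Step 12 (Proposed new method). Possible failures are over-reduction of the silyl carboxylate by copper hydride, carboxylation at C18 instead of C20, acid-induced oligomerisation of the vinylpyrrole, and poor facial selectivity or equilibration at C18 towards the cis lactone. The fallback sets out from 15 and returns at 23 with known chemistry. Friedel–Crafts acylation of 15 at C3 with methyl 4-chloro-4-oxobutanoate (ZnCl2, CH2Cl2, 0 °C) would give methyl 4-oxo-4-(tetracycl-3-yl)butanoate F1. Asymmetric transfer hydrogenation of this ketone (RuCl[(R,R)-TsDPEN](p-cymene), HCO2H/Et3N) would give the 18R hydroxy ester F2, which should close with loss of methanol to the unmethylated 18R lactone F3. Kinetic enolisation of the less hindered CH2 lactone (LiN(iPr)2, 1.05 equiv, THF, −78 °C) and MeI would then place the C20 methyl anti to the C18 pyrrolyl group and give 23.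

Step 9. Possible failures are slow or incomplete hydrogenation of the tetrasubstituted, pyrrole-conjugated alkene, and loss of facial control or pyrrole reduction under forcing conditions. The fallback sets out from 11 and returns at 15. Esterification of 11 with 2-(diethoxyphosphoryl)acetic acid (DCC, DMAP) would give phosphonoacetate F4, and intramolecular Horner–Wadsworth–Emmons reaction (LiCl, DBU) the trisubstituted butenolide F5. Hydrogenation (H2, Pd/C) should give the cis-fused unmethylated lactone F6. LiN(iPr)2 and dimethylmethyleneiminium iodide would give Mannich base F7, and quaternisation (MeI) with elimination (NaHCO3) the α-methylene lactone F8. Its hydrogenation from the convex face (H2, Pd/C) places the methyl on the concave face and gives 15.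

Step 5. Possible failures are self-condensation of the aldehyde, competing N- versus C-attack leading to stalled intermediates, and low conversion of the hindered bicyclic enaminone. The fallback sets out from 8 and returns at 10. N-alkylation of 8 with 2-bromo-1,1-diethoxyethane (NaH, NaI, DMF, 60 °C) would give the N-(2,2-diethoxyethyl) enaminone F9. CF3CO2H in CH2Cl2 should then form the oxocarbenium ion, which the enaminone α-carbon (C1) attacks; loss of two ethanol gives the pyrrole 10.

**Further compounds**
F1 | step 12 | methyl 4-oxo-4-(tetracycl-3-yl)butanoate | CC[C@H]1[C@@H]2OC(=O)[C@H](C)[C@@H]2c2cc(C(=O)CCC(=O)OC)n3c2[C@@H]1CCCC3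
F2 | step 12 | methyl (4R)-4-hydroxy-4-(tetracycl-3-yl)butanoate | CC[C@H]1[C@@H]2OC(=O)[C@H](C)[C@@H]2c2cc([C@H](O)CCC(=O)OC)n3c2[C@@H]1CCCC3
F3 | step 12 | (18R)-20-demethyl target lactone | CC[C@H]1[C@@H]2OC(=O)[C@H](C)[C@@H]2c2cc([C@H]3CCC(=O)O3)n3c2[C@@H]1CCCC3
F4 | step 9 | (9R,10R,11S)-11-[2-(diethoxyphosphoryl)acetoxy]-10-ethyl-12-oxo tricyclic pyrrole | CC[C@H]1[C@H](OC(=O)CP(=O)(OCC)OCC)C(=O)c2ccn3c2[C@@H]1CCCC3
F5 | step 9 | (9R,10R,11S)-fused butenolide without C13 methyl | CC[C@H]1[C@@H]2OC(=O)C=C2c2ccn3c2[C@@H]1CCCC3
F6 | step 9 | (9R,10R,11S,12R)-cis-fused lactone without C13 methyl | CC[C@H]1[C@@H]2OC(=O)C[C@@H]2c2ccn3c2[C@@H]1CCCC3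
F7 | step 9 | 13-(dimethylaminomethyl) lactone (C13 epimers) | CC[C@H]1[C@@H]2OC(=O)C(CN(C)C)[C@@H]2c2ccn3c2[C@@H]1CCCC3
F8 | step 9 | 13-methylene lactone | CC[C@H]1[C@@H]2OC(=O)C(=C)[C@@H]2c2ccn3c2[C@@H]1CCCC3
F9 | step 5 | (5aR,6S)-1-(2,2-diethoxyethyl)-6-ethyl-1,2,3,4,5,5a,6,7-octahydro-8H-1-benzazepin-8-one | CC[C@H]1CC(=O)C=C2[C@@H]1CCCCN2CC(OCC)OCC
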